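**Strategy.** Both halves of the target are the same arene, 2,4,6-trihydroxypropiophenone, in two alkylation states. The route therefore does not couple a preformed filicinic acid: it assembles the fully aromatic diarylmethane and dearomatises last. The key step is a ring-selective dearomative gem-dimethylation. It exploits that the chromene benzene ring is hexasubstituted, whereas the other propionylphloroglucinol ring keeps one aromatic C–H between two hydroxyl groups. Two C-methylations there create the quaternary C4 (two methyl groups) of the cyclohexadienone ring, its enolised triketone array and the final substitution pattern in one operation. The precursor is the chromene arene joined through the CH2 bridge to an unmodified propionylphloroglucinol ring.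

Key step: step 3

Remark: the target has no stereogenic centre (the ring carbon C(CH3)2 carries two identical methyl groups) and no configurationally free double bond, so it is achiral and "single enantiomer" is moot; it is made as the enol tautomer drawn in the given SMILES.

Step 1
Reactants: 1 flopropione, 1-(2,4,6-trihydroxyphenyl)propan-1-one; 2 prenal, 3-methylbut-2-enal
Product: 4 1-(5,7-dihydroxy-2,2-dimethyl-2H-chromen-8-yl)propan-1-one, via o-quinone methide 3 (not isolated)
Conditions: 1 (1.5 equiv), 2 (1.0 equiv), pyridine, 110 °C, Ar
Reagents that add atoms: none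
Why: Amine-mediated Knoevenagel-type condensation of the enal at C3 of the phloroglucinol ring gives the (Z)-dienone 3, whose oxa-6π electrocyclisation (formal [3+3] chromene annulation) should close mainly through the oxygen next to the acyl-bearing carbon, because that dienone keeps the chelated 2-acyl-1,3-dione array, while the excess of 1 suppresses a second annulation and the minor 6-propanoyl isomer is removed by chromatography.

Step 2
Reactants: 4 1-(5,7-dihydroxy-2,2-dimethyl-2H-chromen-8-yl)propan-1-one; 1 flopropione
Product: 7 1-{3-[(5,7-dihydroxy-2,2-dimethyl-8-propanoyl-2H-chromen-6-yl)methyl]-2,4,6-trihydroxyphenyl}propan-1-one, via Mannich base 5 (not isolated), via o-quinone methide 6 (not isolated)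
Conditions: Me2N=CH2+ I− (1.0 equiv), MeCN, 0 °C to rt; then 1 (4 equiv), NaOAc (1.1 equiv), 80 °C
Reagents that add atoms: Eschenmoser's salt (N,N-dimethylmethylideneammonium iodide), C=[N+](C)C.[I-]
Why: Mannich aminomethylation occurs at C6, the only free ring carbon of 4, and on warming the acidic Mannich base 5 loses dimethylamine to the o-quinone methide 6, which is trapped in a Michael (Friedel–Crafts-type) addition by C3 of flopropione, the fourfold excess of which suppresses 2:1 adducts.

Step 3
Reactants: 7 1-{3-[(5,7-dihydroxy-2,2-dimethyl-8-propanoyl-2H-chromen-6-yl)methyl]-2,4,6-trihydroxyphenyl}propan-1-one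
Product: 9 2-[(5,7-dihydroxy-2,2-dimethyl-8-propanoyl-2H-chromen-6-yl)methyl]-3,5-dihydroxy-4,4-dimethyl-6-propanoylcyclohexa-2,5-dien-1-one (target), via monomethyl diarylmethane 8 (not isolated)
Conditions: NaOMe (4.0 equiv), MeI (2.2 equiv), MeOH, 0 °C to rt, Ar; then 1 M HCl
Reagents that add atoms: iodomethane, CI
Why: The sodium polyphenolate of 7 is C-alkylated by MeI in an SN2 step at C5 of the propionylphloroglucinol ring, its only unsubstituted ring carbon and one flanked by two phenoxide oxygens, to give 8; a second SN2 C-methylation at the same carbon breaks aromaticity, and the dienone tautomerises to the chelated enol of the 2-acylcyclohexane-1,3,5-trione, which is the acylfilicinic acid ring. The closest known reaction type is the dearomative gem-dimethylation of acylphloroglucinols to acylfilicinic acids with MeI and NaOMe in methanol (alkylative dearomatisation of a phenolate). No ring is closed and no stereocentre is formed, because the new quaternary carbon carries two identical methyl groups. The step needs ring and site selectivity: the chromene ring has no C–H, and the two other oxygen-flanked ring carbons (C3 of the reacting ring in 8 and C6 of the chromene) both carry the bulky diarylmethane CH2, so the methyl-bearing carbon should be the least hindered nucleophilic site. C- over O-alkylation is favoured by the hydrogen-bonding solvent, the sodium counter-ion and the soft electrophile, and the sequence should stop at the product because its vinylogous-acid anion is far less nucleophilic than a phenolate when MeI is kept near two equivalents. Low temperature limits base-induced retro-Michael scission of the CH2 bridge.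

**Compound list**
1 | flopropione, 1-(2,4,6-trihydroxyphenyl)propan-1-one | CCC(=O)c1c(O)cc(O)cc1O | starting material
2 | prenal, 3-methylbut-2-enal | CC(C)=CC=O | starting material
3 | (6Z)-3,5-dihydroxy-6-(3-methylbut-2-en-1-ylidene)-2-propanoylcyclohexa-2,4-dien-1-one (o-quinone methide) | CCC(=O)C1=C(O)C=C(O)/C(=C/C=C(C)C)C1=O | intermediate
4 | 1-(5,7-dihydroxy-2,2-dimethyl-2H-chromen-8-yl)propan-1-one | CCC(=O)c1c(O)cc(O)c2C=CC(C)(C)Oc12 | intermediate
5 | 1-{6-[(dimethylamino)methyl]-5,7-dihydroxy-2,2-dimethyl-2H-chromen-8-yl}propan-1-one (Mannich base) | CCC(=O)c1c(O)c(CN(C)C)c(O)c2C=CC(C)(C)Oc12 | intermediate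
6 | 5-hydroxy-2,2-dimethyl-6-methylidene-8-propanoyl-2H-chromen-7(6H)-one (o-quinone methide) | CCC(=O)C1=C2OC(C)(C)C=CC2=C(O)C(=C)C1=O | intermediate
7 | 1-{3-[(5,7-dihydroxy-2,2-dimethyl-8-propanoyl-2H-chromen-6-yl)methyl]-2,4,6-trihydroxyphenyl}propan-1-one | CCC(=O)c1c(O)cc(O)c(Cc2c(O)c3C=CC(C)(C)Oc3c(C(=O)CC)c2O)c1O | intermediate
8 | 1-{3-[(5,7-dihydroxy-2,2-dimethyl-8-propanoyl-2H-chromen-6-yl)methyl]-2,4,6-trihydroxy-5-methylphenyl}propan-1-one | CCC(=O)c1c(O)c(C)c(O)c(Cc2c(O)c3C=CC(C)(C)Oc3c(C(=O)CC)c2O)c1O | intermediate
9 | 2-[(5,7-dihydroxy-2,2-dimethyl-8-propanoyl-2H-chromen-6-yl)methyl]-3,5-dihydroxy-4,4-dimethyl-6-propanoylcyclohexa-2,5-dien-1-one | CCC(=O)C1=C(O)C(C)(C)C(O)=C(Cc2c(O)c3c(c(C(=O)CC)c2O)OC(C)(C)C=C3)C1=O | target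

**Step count.** Total: 3 steps. Longest linear sequence: 3 steps (1 → 4 → 7 → 9).

**Steps most likely to fail, with fallbacks**

1. Step 3 (key step). The second methylation may go to one of the bridge-bearing ring carbons instead of the methyl-bearing one, a third methyl group may be introduced, or the base may cleave the CH2 bridge by retro-Michael scission and scramble the two halves. Fallback: dearomatise before the bridge is made. The fallback sets out from 1 and comes back at 9. Flopropione 1 would be gem-dimethylated as the monomer (NaOMe, MeI, MeOH, 0 °C to rt) to propanoylfilicinic acid F1 (3,5-dihydroxy-4,4-dimethyl-2-propanoylcyclohexa-2,5-dien-1-one), which has a single nucleophilic ring C–H. F1 would then take the place of 1 in the second half of step 2: the Mannich base 5 generated from 4 is warmed with F1 and NaOAc in MeCN, and the o-quinone methide 6 is trapped by F1 to give 9 directly.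

2. Step 1. The pyran ring may close through the para-hydroxyl group, giving the 6-propanoyl chromene as the main isomer, or both free ring positions may be annulated. Fallback: remove the choice of oxygen by masking the para-hydroxyl group. The fallback sets out from 1 and comes back at 4. Selective etherification of the non-chelated, most acidic 4-OH (MOMCl 1.0 equiv, iPr2NEt, CH2Cl2, 0 °C) would give 1-[2,6-dihydroxy-4-(methoxymethoxy)phenyl]propan-1-one F2. Annulation with 2 (pyridine, 110 °C) can then close only through an ortho-hydroxyl group, giving 1-[7-hydroxy-5-(methoxymethoxy)-2,2-dimethyl-2H-chromen-8-yl]propan-1-one F3. Acetal cleavage (HCl, MeOH, rt) would return 4.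

3. Step 2. The o-quinone methide may be consumed by twofold alkylation of the doubly nucleophilic flopropione ring or by self-addition, or the amine may be lost too slowly. Fallback: make the bridge by homo-coupling and desymmetrise afterwards. The fallback sets out from 1 and comes back at 7. Flopropione 1 (3 equiv) with aqueous formaldehyde (1 equiv) in dilute aqueous NaOH at 0 °C would give the symmetric bis(2,4,6-trihydroxy-3-propanoylphenyl)methane F4 with no cross-selectivity issue. Statistical mono-annulation of F4 with prenal 2 (0.8 equiv, pyridine, 110 °C), with recycling of unreacted F4, would then give 7.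

Further compounds
F1 | step 3 | propanoylfilicinic acid, 3,5-dihydroxy-4,4-dimethyl-2-propanoylcyclohexa-2,5-dien-1-one | CCC(=O)C1=C(O)C(C)(C)C(O)=CC1=O
F2 | step 1 | 1-[2,6-dihydroxy-4-(methoxymethoxy)phenyl]propan-1-one | CCC(=O)c1c(O)cc(OCOC)cc1O
F3 | step 1 | 1-[7-hydroxy-5-(methoxymethoxy)-2,2-dimethyl-2H-chromen-8-yl]propan-1-one | CCC(=O)c1c(O)cc(OCOC)c2C=CC(C)(C)Oc12
F4 | step 2 | bis(2,4,6-trihydroxy-3-propanoylphenyl)methane | CCC(=O)c1c(O)cc(O)c(Cc2c(O)cc(O)c(C(=O)CC)c2O)c1O
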